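**Retrosynthetic overview**
1. Oxolane numbering: O1, C2 (aryl), C3 (CH2OAc arm), C4 (OH and arylmethyl), C5 (CH2). The target is (2S,3R,4S), with aryl and OH on one face and the arm and arylmethyl group on the other. The last operations are selective acetylation of the primary OH of di-O-benzylolivil and phenol debenzylation.
2. Key disconnection: the C3–C4 ring bond and, in the same operation, the C–O bond of the C3 arm. This leads back to an acyclic α-(1-arylallyloxy) ketone. In the forward direction it is a SmI2 ketyl–olefin 5-exo cyclisation followed by O2 oxygenation of the primary alkylsamarium.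
3. Enabling feature: C4 is a tertiary carbinol (a masked ketone) next to C3 with its one-carbon oxygenated arm (a masked vinyl group), and the two are linked through C5–O1–C2. The open form is therefore a 3-oxa-5-hexenyl ketyl, and its only stereocentre, the benzylic and allylic C2, steers both new centres.
4. The ketone comes from a Weinreb amide ether and a benzylic Grignard reagent. The ether comes from (S)-1-arylallyl alcohol (vinyl Grignard addition to O-benzylvanillin, then lipase resolution) and a bromoacetamide.
5. Ring order: both arene rings are bought. The oxolane is the only ring made, and it is closed in the key step.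

Key step: step 6

**Route**

Step 1
Reactants: 1 4-(benzyloxy)-3-methoxybenzaldehyde (O-benzylvanillin); 2 vinylmagnesium bromide
Product: 3 rac-1-[4-(benzyloxy)-3-methoxyphenyl]prop-2-en-1-ol
Conditions: THF, -78 °C to 0 °C; aq. NH4Cl
Reagents that add atoms: none
Why: Grignard 1,2-addition of a vinyl nucleophile to a non-enolisable aromatic aldehyde; the carbinol centre forms racemic and is resolved in step 2.

Step 2
Reactants: 3 rac-1-[4-(benzyloxy)-3-methoxyphenyl]prop-2-en-1-ol
Product: 4 (S)-1-[4-(benzyloxy)-3-methoxyphenyl]prop-2-en-1-ol
Conditions: immobilised Candida antarctica lipase B, vinyl acetate, MTBE, 30 °C, run slightly past half conversion; chromatography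
Reagents that add atoms: none
Why: Lipase-catalysed kinetic resolution by irreversible transesterification: by the empirical large/medium-substituent rule for secondary alcohols the enzyme should acetylate the (R)-alcohol (aryl large, vinyl medium) and leave (S)-4, whose purity rises on going beyond half conversion, and this sets C2 of the target.

Step 3
Reactants: 4 (S)-1-[4-(benzyloxy)-3-methoxyphenyl]prop-2-en-1-ol; 5 2-bromo-N-methoxy-N-methylacetamide
Product: 6 2-{[(1S)-1-[4-(benzyloxy)-3-methoxyphenyl]prop-2-en-1-yl]oxy}-N-methoxy-N-methylacetamide
Conditions: NaH, THF–DMF, 0 °C; then 5, 0 °C to rt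
Reagents that add atoms: none
Why: Williamson ether synthesis (SN2 at the primary α-bromo amide carbon) that breaks no bond at the stereocentre, so the (S) configuration is kept.

Step 4
Reactants: 7 [4-(benzyloxy)-3-methoxyphenyl]methanol
Product: 8 1-(benzyloxy)-4-(chloromethyl)-2-methoxybenzene
Conditions: SOCl2, CH2Cl2, 0 °C; used crude
Reagents that add atoms: thionyl chloride, O=S(Cl)Cl
Why: Chlorodehydroxylation of an electron-rich benzylic alcohol with thionyl chloride, which is fast at low temperature and leaves the aryl benzyl and methyl ethers untouched.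

Step 5
Reactants: 8 1-(benzyloxy)-4-(chloromethyl)-2-methoxybenzene; 6 Weinreb amide ether
Product: 10 1-[4-(benzyloxy)-3-methoxyphenyl]-3-{[(1S)-1-[4-(benzyloxy)-3-methoxyphenyl]prop-2-en-1-yl]oxy}propan-2-one, via benzylic Grignard reagent 9 (not isolated)
Conditions: Mg turnings, THF (dilute), 0 °C, slow addition of 8; then 6, -78 °C to 0 °C; aq. NH4Cl
Reagents that add atoms: none
Why: Grignard formation followed by Weinreb ketone synthesis: the chelated tetrahedral adduct persists until work-up, so one addition gives the ketone, and the stereocentre is remote from the reacting carbonyl.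

Step 6
Reactants: 10 allyloxy ketone
Product: 12 (3S,4R,5S)-5-[4-(benzyloxy)-3-methoxyphenyl]-3-{[4-(benzyloxy)-3-methoxyphenyl]methyl}-4-(hydroxymethyl)oxolan-3-ol (di-O-benzylolivil), via cyclised alkylsamarium alkoxide 11 (not isolated)
Conditions: SmI2 (2.5 equiv), HMPA, THF, 0 °C, no proton source, slow addition of 10; then dry O2, -78 °C to rt; aq. work-up
Reagents that add atoms: dioxygen, O=O
Why: SmI2–HMPA transfers one electron to the ketone, the samarium ketyl at C4 adds to the internal vinyl carbon C3, a second SmI2 reduces the primary exocyclic radical to the alkylsamarium(III) 11, and dry O2 turns its C–Sm bond into C–O, so one flask makes the C3–C4 bond, the oxolane, two stereocentres and the oxygen of the arm. The closest known reaction type is the SmI2–HMPA ketyl–olefin cyclisation of unactivated olefinic ketones run without a proton source and followed by trapping of the alkylsamarium with an electrophile (O2 among them), and 5-exo closures of α-benzyloxy ketyls from sugar-derived hex-5-enals under the same reagent show that an α-alkoxy group can survive. The oxolane closes 5-exo-trig through a chair-like transition state of the 5-hexenyl radical type (here 3-oxa). C3 is controlled by the existing C2 stereocentre, whose aryl group takes the pseudo-equatorial allylic position and so ends trans to the new CH2 arm. C4 is controlled by the bulky, electron-rich O–Sm(HMPA)n group, which turns away from the alkene terminus, so that oxygen ends trans and the arylmethyl group cis to the arm, which together is the (2S,3R,4S) array of the target. Ring closure must outrun loss of the α-alkoxy group, six-membered attack of the ketyl on the C2 arene and protonation of 11, and this should be secured by the fast 5-exo mode, the electron-rich and therefore poorly accepting arenes, the absence of any proton source and the slow addition of 10 to excess reductant.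

Step 7
Reactants: 12 di-O-benzylolivil
Product: 13 [(2S,3R,4S)-2-[4-(benzyloxy)-3-methoxyphenyl]-4-{[4-(benzyloxy)-3-methoxyphenyl]methyl}-4-hydroxyoxolan-3-yl]methyl acetate
Conditions: Ac2O (1.1 equiv), pyridine, CH2Cl2, 0 °C
Reagents that add atoms: acetic anhydride, CC(=O)OC(C)=O
Why: Sterically controlled O-acylation in which the primary OH reacts and the tertiary C4–OH stays free under these mild conditions; no stereocentre is touched.

Step 8
Reactants: 13 di-O-benzylolivil monoacetate
Product: 14 olivil monoacetate, [(2S,3R,4S)-4-hydroxy-2-(4-hydroxy-3-methoxyphenyl)-4-[(4-hydroxy-3-methoxyphenyl)methyl]oxolan-3-yl]methyl acetate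
Conditions: H2 (1 atm), 10% Pd/C, EtOAc–EtOH, rt, stopped after uptake of 2 equiv
Reagents that add atoms: none
Why: Catalytic hydrogenolysis in a neutral medium should cleave the two aryl benzyl ethers faster than the ring C2–O1 benzylic ether, the acetate and the tertiary alcohol are inert, and no stereocentre is touched.

**Compound list**
1 | 4-(benzyloxy)-3-methoxybenzaldehyde | COc1cc(C=O)ccc1OCc1ccccc1 | starting material
2 | vinylmagnesium bromide | C=C[Mg]Br | starting material
3 | rac-1-[4-(benzyloxy)-3-methoxyphenyl]prop-2-en-1-ol | OC(c1ccc(OCc2ccccc2)c(OC)c1)C=C | intermediate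
4 | (S)-1-[4-(benzyloxy)-3-methoxyphenyl]prop-2-en-1-ol | O[C@H](c1ccc(OCc2ccccc2)c(OC)c1)C=C | intermediate
5 | 2-bromo-N-methoxy-N-methylacetamide | CON(C)C(=O)CBr | starting material
6 | 2-{[(1S)-1-[4-(benzyloxy)-3-methoxyphenyl]prop-2-en-1-yl]oxy}-N-methoxy-N-methylacetamide | CON(C)C(=O)CO[C@H](c1ccc(OCc2ccccc2)c(OC)c1)C=C | intermediate
7 | [4-(benzyloxy)-3-methoxyphenyl]methanol | COc1cc(CO)ccc1OCc1ccccc1 | starting material
8 | 1-(benzyloxy)-4-(chloromethyl)-2-methoxybenzene | COc1cc(CCl)ccc1OCc1ccccc1 | intermediate
9 | 4-(benzyloxy)-3-methoxybenzylmagnesium chloride (not isolated) | COc1cc(C[Mg]Cl)ccc1OCc1ccccc1 | intermediate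
10 | 1-[4-(benzyloxy)-3-methoxyphenyl]-3-{[(1S)-1-[4-(benzyloxy)-3-methoxyphenyl]prop-2-en-1-yl]oxy}propan-2-one | COc1cc(CC(=O)CO[C@H](c2ccc(OCc3ccccc3)c(OC)c2)C=C)ccc1OCc1ccccc1 | intermediate
11 | cyclised oxolane carrying C4–O–SmI2 and C3–CH2–SmI2, same spatial arrangement as 12 (not isolated) | COc1cc(C[C@@]2(O[Sm](I)I)CO[C@H](c3ccc(OCc4ccccc4)c(OC)c3)[C@H]2C[Sm](I)I)ccc1OCc1ccccc1 | intermediate
12 | di-O-benzylolivil | COc1cc(C[C@@]2(O)CO[C@H](c3ccc(OCc4ccccc4)c(OC)c3)[C@H]2CO)ccc1OCc1ccccc1 | intermediate
13 | di-O-benzylolivil monoacetate | COc1cc(C[C@@]2(O)CO[C@H](c3ccc(OCc4ccccc4)c(OC)c3)[C@H]2COC(C)=O)ccc1OCc1ccccc1 | intermediate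
14 | olivil monoacetate | COc1cc(C[C@@]2(O)CO[C@H](c3ccc(O)c(OC)c3)[C@H]2COC(C)=O)ccc1O | target

**Step count**
Total step count: 8.
Longest linear sequence: 7 (steps 1, 2, 3, 5, 6, 7, 8).

**Steps most likely to fail**

Step 6.
- What may go wrong: reductive expulsion of the α-alkoxy group from the ketyl before ring closure.
- What may go wrong: premature protonation of the alkylsamarium by still unreduced, enolisable ketone, so that the arm is never oxygenated.
- What may go wrong: inefficient oxygen transfer from O2.
- Fallback: it sets out from 10 and brings the oxygen of the arm in as boron on an activated acceptor. Cross metathesis of 10 with vinylboronic acid pinacol ester (Hoveyda–Grubbs second-generation catalyst, CH2Cl2, 40 °C) should give the (E)-alkenylboronate ketone F1. SmI2 in THF–MeOH at -78 °C without HMPA should close the same C3–C4 bond 5-exo. The ketyl adds to the carbon β to boron, and the α-boryl radical is reduced and protonated in situ. This extends the known Giese-type addition of α-oxygenated radicals to alkenylboronic esters and should give the cyclised pinacol boronate F2. The faster closure and the protic medium remove both the long-lived alkylsamarium and the time available for fragmentation. Oxidation of F2 with NaBO3 in THF–water comes back to the route at 12.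

Step 5.
- What may go wrong: Wurtz-type homocoupling during magnesium insertion into the electron-rich benzylic chloride.
- What may go wrong: enolisation of the amide instead of addition.
- Fallback: it sets out from 4, moves the disconnection to the aryl–CH2 bond and uses an aryl rather than a benzyl organometallic. Alcohol 4 is glycidylated with racemic epichlorohydrin (50% aq. NaOH, Bu4NHSO4) to the glycidyl ether F3, an epimer mixture at the oxirane carbon. Commercial 1-(benzyloxy)-4-bromo-2-methoxybenzene is converted with Mg into the arylmagnesium bromide F4. With catalytic CuI in THF at -30 °C this reagent opens F3 at the terminal carbon to the secondary alcohol F5, a carbinol epimer mixture. Dess–Martin oxidation removes that centre and comes back to the route at 10.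

Step 3.
- What may go wrong: attack of the alkoxide on the amide carbonyl.
- What may go wrong: base-induced breakdown of the N-methoxy amide.
- What may go wrong: base-induced isomerisation of the allylic alkoxide.
- Fallback: it sets out from 4 and separates ether formation from amide formation. Compound 4 is alkylated with bromoacetic acid and NaH (2.2 equiv, THF, 0 °C to rt); the sodium carboxylate offers no electrophilic carbonyl. This gives the alkoxyacetic acid F6. Coupling of F6 with N,O-dimethylhydroxylamine hydrochloride (EDC, N-methylmorpholine, CH2Cl2) comes back to the route at 6.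

**Further compounds**
F1 | step 6 | (E)-alkenylboronate ketone: 10 with the vinyl terminus carrying a pinacol boronate | COc1cc(CC(=O)CO[C@H](c2ccc(OCc3ccccc3)c(OC)c2)/C=C/B2OC(C)(C)C(C)(C)O2)ccc1OCc1ccccc1
F2 | step 6 | cyclised pinacol boronate: 12 with CH2–B(pin) in place of CH2OH | COc1cc(C[C@@]2(O)CO[C@H](c3ccc(OCc4ccccc4)c(OC)c3)[C@H]2CB5OC(C)(C)C(C)(C)O5)ccc1OCc1ccccc1
F3 | step 5 | glycidyl ether of 4 (epimers at the oxirane carbon) | C(C1CO1)O[C@H](c1ccc(OCc2ccccc2)c(OC)c1)C=C
F4 | step 5 | 4-(benzyloxy)-3-methoxyphenylmagnesium bromide | COc1cc([Mg]Br)ccc1OCc1ccccc1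
F5 | step 5 | 1-[4-(benzyloxy)-3-methoxyphenyl]-3-{[(1S)-1-[4-(benzyloxy)-3-methoxyphenyl]prop-2-en-1-yl]oxy}propan-2-ol (carbinol epimers) | COc1cc(CC(O)CO[C@H](c2ccc(OCc3ccccc3)c(OC)c2)C=C)ccc1OCc1ccccc1
F6 | step 3 | 2-{[(1S)-1-[4-(benzyloxy)-3-methoxyphenyl]prop-2-en-1-yl]oxy}acetic acid | OC(=O)CO[C@H](c1ccc(OCc2ccccc2)c(OC)c1)C=C
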